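**Strategy**

The 1,3-cyclohexadiene of ring A (C4a=C5–C6=C7, with sp3 C8 and C8a bearing trans substituents; naphthalen-2-one numbering) is the retron of a 2-pyrone/alkene Diels–Alder reaction followed by loss of CO2. The route rests on closing ring B at the ring-fusion bond C4a–C8a in this way. The precursor is a 3,4,6-trisubstituted 2-pyrone, already carrying the ketal-masked acetonyl and the methyl group, tethered from its C6 through the C3–C2–C1 stereotriad to an (E,E)-diene that bears the complete side chain. On heating, C4a–C8a and C7–C8 form, CO2 leaves, and both rings, the diene and the C8/C8a stereocentres arise in one operation.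

Key step: step 19

Core numbering used below: C1 (CHMe), C2 (C=O), C3 (CHMe), C4 (CH2), C4a, C5 (=CH), C6 (CMe), C7 (C–CH2COMe), C8 (CH bearing the side chain), C8a.

Remark on the chemistry: the absolute sense of the two reagent-controlled steps (4 and 12) is assigned from the accepted models and is not independently confirmed; the antipodal reagent is equally available should the sense prove opposite.

**Tether fragment (steps 1–5)**

Step 1
Reactants: 1 (R)-4-benzyl-3-propionyloxazolidin-2-one
Product: 3 (R)-4-benzyl-3-[(S)-2-methylpent-4-ynoyl]oxazolidin-2-one, via sodium (Z)-enolate 2 (not isolated)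
Conditions: NaN(SiMe3)2 (NaHMDS), THF, −78 °C; propargyl bromide, −78 → −40 °C
Reagents that add atoms: propargyl bromide, C#CCBr
Why: Evans asymmetric alkylation, in which the chelated (Z)-enolate is attacked on the face opposite the benzyl group and so sets the future C3 methyl centre.

Step 2
Reactants: 3 (R)-4-benzyl-3-[(S)-2-methylpent-4-ynoyl]oxazolidin-2-one
Product: 4 (S)-2-methylpent-4-yn-1-ol
Conditions: LiBH4, MeOH (1 equiv), Et2O, 0 °C
Reagents that add atoms: none
Why: reductive cleavage of the imide by borohydride should release the auxiliary without touching the stereocentre.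

Step 3
Reactants: 4 (S)-2-methylpent-4-yn-1-ol
Product: 5 (S)-2-methylpent-4-ynal
Conditions: Dess–Martin periodinane, NaHCO3, CH2Cl2, 0 °C → rt; used at once
Reagents that add atoms: none
Why: buffered Dess–Martin oxidation should give the α-chiral aldehyde without epimerisation.

Step 4
Reactants: 5 (S)-2-methylpent-4-ynal
Product: 7 (3R,4R,5S)-3,5-dimethyloct-1-en-7-yn-4-ol, via borinate ester 6 (not isolated)
Conditions: cis-2-butene, n-BuLi, KOt-Bu, THF, −78 → −45 °C; (−)-Ipc2BOMe, −78 °C; BF3·OEt2; then 5, −78 °C; NaOH, H2O2, 0 °C → rt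
Reagents that add atoms: (Z)-crotylbis(isopinocampheyl)borane from (+)-α-pinene, C/C=C\CB([C@@H]1C[C@@H]2C[C@H]([C@H]1C)C2(C)C)[C@@H]1C[C@@H]2C[C@H]([C@H]1C)C2(C)C
Why: Brown crotylboration through a closed chair transition state, in which the (Z)-crotyl geometry gives the syn relationship and the isopinocampheyl groups direct si-face attack, sets the carbinol centre and the adjacent methyl centre (future C2 and C1) as the syn,syn triad.

Step 5
Reactants: 7 (3R,4R,5S)-3,5-dimethyloct-1-en-7-yn-4-ol
Product: 8 triethyl{[(3R,4R,5S)-3,5-dimethyloct-1-en-7-yn-4-yl]oxy}silane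
Conditions: Et3SiOTf, 2,6-lutidine, CH2Cl2, −78 → 0 °C
Reagents that add atoms: triethylsilyl triflate, CC[Si](CC)(CC)OS(=O)(=O)C(F)(F)F
Why: silylation of the hindered secondary alcohol with a silyl triflate; the ether holds the C2 oxidation level and locks the C1 centre until after the key step.

**Enol triflate fragment (steps 6–8)**

Step 6
Reactants: 9 methyl levulinate
Product: 10 methyl 3-(2-methyl-1,3-dioxolan-2-yl)propanoate
Conditions: ethylene glycol, p-TsOH (cat.), toluene, reflux, Dean–Stark trap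
Reagents that add atoms: ethylene glycol, OCCO
Why: acid-catalysed ketalisation with azeotropic removal of water masks the future acetonyl ketone so that later basic steps cannot enolise it.

Step 7
Reactants: 10 methyl 3-(2-methyl-1,3-dioxolan-2-yl)propanoate
Product: 12 methyl 2-acetyl-3-(2-methyl-1,3-dioxolan-2-yl)propanoate, via lithium enolate 11 (not isolated)
Conditions: LiN(i-Pr)2 (LDA), THF, −78 °C; N-methoxy-N-methylacetamide, −78 → 0 °C; AcOH quench
Reagents that add atoms: N-methoxy-N-methylacetamide, CC(=O)N(C)OC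
Why: Claisen-type C-acylation of the ester enolate by a Weinreb amide, whose chelated tetrahedral adduct prevents over-addition.

Step 8
Reactants: 12 methyl 2-acetyl-3-(2-methyl-1,3-dioxolan-2-yl)propanoate
Product: 14 methyl (Z)-2-[(2-methyl-1,3-dioxolan-2-yl)methyl]-3-(triflyloxy)but-2-enoate, via sodium enolate 13 (not isolated)
Conditions: NaH, Et2O, 0 °C; Tf2O, −78 → 0 °C
Reagents that add atoms: triflic anhydride, O=S(=O)(OS(=O)(=O)C(F)(F)F)C(F)(F)F
Why: O-sulfonylation of the chelated sodium enolate of the β-keto ester should place the triflate cis to the ester, the geometry needed for the later lactonisation.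

**Pyrone assembly (steps 9–11)**

Step 9
Reactants: 8 triethyl{[(3R,4R,5S)-3,5-dimethyloct-1-en-7-yn-4-yl]oxy}silane; 14 methyl (Z)-2-[(2-methyl-1,3-dioxolan-2-yl)methyl]-3-(triflyloxy)but-2-enoate
Product: 15 methyl (2Z,7S,8R,9R)-3,7,9-trimethyl-2-[(2-methyl-1,3-dioxolan-2-yl)methyl]-8-(triethylsilyloxy)undeca-2,10-dien-4-ynoate
Conditions: Pd(PPh3)2Cl2 (cat.), CuI (cat.), Et3N, THF, rt
Reagents that add atoms: none
Why: Sonogashira coupling of the enol triflate with the terminal alkyne proceeds with retention of alkene geometry, so the ester stays cis to the alkyne.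

Step 10
Reactants: 15 methyl (2Z,7S,8R,9R)-enynoate
Product: 16 (2Z,7S,8R,9R)-3,7,9-trimethyl-2-[(2-methyl-1,3-dioxolan-2-yl)methyl]-8-(triethylsilyloxy)undeca-2,10-dien-4-ynoic acid
Conditions: LiOH, THF/H2O (3:1), 40 °C; then 0.5 M HCl to pH 4 at 0 °C
Reagents that add atoms: lithium hydroxide, [Li+].[OH-]
Why: saponification of the only ester present; the hindered silyl ether and the ketal are stable to aqueous base.

Step 11
Reactants: 16 (2Z,7S,8R,9R)-enynoic acid
Product: 17 6-[(2S,3R,4R)-2,4-dimethyl-3-(triethylsilyloxy)hex-5-en-1-yl]-4-methyl-3-[(2-methyl-1,3-dioxolan-2-yl)methyl]-2H-pyran-2-one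
Conditions: ZnBr2 (10 mol%), THF, rt
Reagents that add atoms: none
Why: Lewis-acid-catalysed 6-endo-dig lactonisation of a (Z)-2-en-4-ynoic acid, for which zinc bromide is known to favour the 2-pyrone over the five-membered ylidene butenolide.

**Side-chain fragment (steps 12–17)**

Step 12
Reactants: 18 2-methyl-2-vinyloxirane (racemic)
Product: 19 (S)-2-methyl-2-(nitromethyl)but-3-en-1-ol
Conditions: Pd2(dba)3·CHCl3 (cat.), (S,S)-DACH-phenyl Trost ligand (cat.), MeNO2 (excess), CH2Cl2, rt
Reagents that add atoms: nitromethane, C[N+](=O)[O-]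
Why: palladium-catalysed asymmetric allylic alkylation of a vinyl epoxide (dynamic kinetic asymmetric transformation), in which the alkoxide of the interconverting π-allyl complex deprotonates nitromethane and directs it to the substituted terminus while the ligand selects the face, sets the quaternary centre.

Step 13
Reactants: 19 (S)-2-methyl-2-(nitromethyl)but-3-en-1-ol
Product: 20 (S)-tert-butyldimethyl{[2-methyl-2-(nitromethyl)but-3-en-1-yl]oxy}silane
Conditions: t-BuMe2SiCl, imidazole, DMF, rt
Reagents that add atoms: tert-butyldimethylsilyl chloride, CC(C)(C)[Si](C)(C)Cl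
Why: standard silylation of the primary neopentyl alcohol.

Step 14
Reactants: 20 (S)-tert-butyldimethyl{[2-methyl-2-(nitromethyl)but-3-en-1-yl]oxy}silane
Product: 22 (R)-2-[(tert-butyldimethylsilyloxy)methyl]-2-methylbut-3-enal, via sodium nitronate 21 (not isolated)
Conditions: NaOMe, MeOH, 0 °C; then TiCl3 (aq.), NH4OAc, pH 5–6, rt
Reagents that add atoms: water, O
Why: reductive Nef reaction, in which TiCl3 reduces the nitronate to an imine that hydrolyses to the aldehyde; the quaternary centre has no acidic hydrogen and cannot epimerise.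

Step 15
Reactants: 22 (R)-2-[(tert-butyldimethylsilyloxy)methyl]-2-methylbut-3-enal
Product: 23 (S)-tert-butyl[(2-ethenyl-2-methylbut-3-yn-1-yl)oxy]dimethylsilane
Conditions: dimethyl (1-diazo-2-oxopropyl)phosphonate, K2CO3, MeOH, 0 °C → rt
Reagents that add atoms: dimethyl (1-diazo-2-oxopropyl)phosphonate, COP(=O)(OC)C(=[N+]=[N-])C(C)=O
Why: Seyferth–Gilbert homologation with the Ohira–Bestmann reagent converts the non-enolisable aldehyde into the terminal alkyne.

Step 16
Reactants: 23 (S)-tert-butyl[(2-ethenyl-2-methylbut-3-yn-1-yl)oxy]dimethylsilane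
Product: 25 tert-butyl{[(2S,3E)-2-ethenyl-4-iodo-2,3-dimethylbut-3-en-1-yl]oxy}dimethylsilane, via alkenylalane 24 (not isolated)
Conditions: Me3Al, Cp2ZrCl2 (0.3 equiv), CH2Cl2, 0 °C → rt; then iodine, THF, −30 → 0 °C
Reagents that add atoms: trimethylaluminium, C[Al](C)C; iodine, [I][I]
Why: zirconium-catalysed syn-carboalumination of the terminal alkyne puts methyl on the internal carbon, and iodinolysis with retention gives the (E)-iodide; the vinyl group reacts much more slowly.

Step 17
Reactants: 25 tert-butyl{[(2S,3E)-2-ethenyl-4-iodo-2,3-dimethylbut-3-en-1-yl]oxy}dimethylsilane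
Product: 26 methyl (2E,4S,5E)-4-[(tert-butyldimethylsilyloxy)methyl]-6-iodo-4,5-dimethylhexa-2,5-dienoate
Conditions: methyl acrylate (5 equiv), second-generation Hoveyda–Grubbs catalyst (5 mol%), toluene, 60 °C
Reagents that add atoms: methyl acrylate, C=CC(=O)OC
Why: cross-metathesis of the monosubstituted vinyl group with the acrylate should give the (E)-enoate, the trisubstituted vinyl iodide being inert to the ruthenium carbene.

**Union, key step and end game (steps 18–23)**

Step 18
Reactants: 17 pyrone with terminal alkene; 26 methyl (2E,4S,5E)-iododienoate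
Product: 27 methyl (2E,4S,5E,7E,9R,10R,11S)-4-[(tert-butyldimethylsilyloxy)methyl]-4,5,9,11-tetramethyl-12-{4-methyl-3-[(2-methyl-1,3-dioxolan-2-yl)methyl]-2-oxo-2H-pyran-6-yl}-10-(triethylsilyloxy)dodeca-2,5,7-trienoate
Conditions: Pd(OAc)2 (10 mol%), Ag2CO3, DMF, 45 °C
Reagents that add atoms: none
Why: Heck reaction, in which the alkenylpalladium from the vinyl iodide inserts the terminal alkene at its CH2 end and β-hydride elimination gives the conjugated (E,E)-diene, with the silver salt suppressing double-bond migration.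

Step 19
Reactants: 27 pyrone trienoate
Product: 29 silyl-protected bicyclic diene (1R,2R,3S,8S,8aR), via bridged lactone 28 (not isolated)
Conditions: toluene (0.005 M), BHT, 150 °C, sealed tube
Reagents that add atoms: none
Why: Thermal intramolecular [4+2] cycloaddition of the 2-pyrone (pyrone C6 and C3 become C4a and C7) with the tethered (E)-alkene gives the 2-oxabicyclo[2.2.2]oct-5-en-3-one 28, which loses CO2 by retro-[4+2] to unveil the C4a=C5–C6=C7 diene; the closest known reaction type is the intramolecular pyrone Diels–Alder/decarboxylation route to fused cyclohexadienes. Ring B closes through the four-carbon tether (C4, C3, C2, C1) by the C4a–C8a bond, and ring A closes in the same event as the cycloaddition ring by the C7–C8 bond. C8a and C8 are set trans by suprafacial addition to the (E)-alkene. Their absolute sense comes from a chair-like tether in which the C1 and C3 methyl groups and the C2 silyloxy group are all equatorial, so that C8 ends up trans to the C1 methyl; both bridge orientations of 28 converge because the bridgehead centres vanish with the CO2. The step needs facial selectivity and periselectivity (pyrone as 4π partner, proximal alkene of the side-chain diene as 2π partner), both secured by the tether length. It also needs a temperature below the onset of [1,5]-hydrogen shifts in the product diene.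

Step 20
Reactants: 29 silyl-protected bicyclic diene
Product: 30 C2 alcohol (1R,2R,3S,8S,8aR)
Conditions: HF·pyridine, pyridine, THF, 0 °C
Reagents that add atoms: none
Why: buffered fluoride should cleave the triethylsilyl ether much faster than the neopentyl TBS ether (selective desilylation), and the dioxolane is stable.

Step 21
Reactants: 30 C2 alcohol
Product: 31 C2 ketone (1R,3S,8S,8aR)
Conditions: Dess–Martin periodinane, NaHCO3, CH2Cl2, rt
Reagents that add atoms: none
Why: Dess–Martin oxidation gives the ring ketone; C1 and C3 already hold the all-equatorial, thermodynamically preferred configuration.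

Step 22
Reactants: 31 C2 ketone methyl ester
Product: 32 carboxylic acid (ketal and TBS ether retained)
Conditions: LiOH, THF/H2O, 0 °C → rt; then 0.5 M HCl to pH 4
Reagents that add atoms: lithium hydroxide, [Li+].[OH-]
Why: saponification of the unhindered methyl enoate while the acetonyl ketone is still masked, so the dienyl ketone cannot enolise under base.

Step 23
Reactants: 32 carboxylic acid
Product: 33 target CNP0260948.1
Conditions: 1 M HCl, THF, rt
Reagents that add atoms: water, O
Why: mild aqueous acid hydrolyses the dioxolane and the primary TBS ether in one operation to release the acetonyl ketone and the hydroxymethyl group.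

**Compound list**

1 | (R)-4-benzyl-3-propionyloxazolidin-2-one | CCC(=O)N1[C@H](Cc2ccccc2)COC1=O | starting material
2 | sodium (Z)-enolate of 1 | C/C=C(\[O-])N1[C@H](Cc2ccccc2)COC1=O.[Na+] | intermediate
3 | (R)-4-benzyl-3-[(S)-2-methylpent-4-ynoyl]oxazolidin-2-one | C#CC[C@H](C)C(=O)N1[C@H](Cc2ccccc2)COC1=O | intermediate
4 | (S)-2-methylpent-4-yn-1-ol | C#CC[C@H](C)CO | intermediate
5 | (S)-2-methylpent-4-ynal | C#CC[C@H](C)C=O | intermediate
6 | bis(isopinocampheyl)borinate ester of 7 | C#CC[C@H](C)[C@@H](OB([C@@H]1C[C@@H]2C[C@H]([C@H]1C)C2(C)C)[C@@H]1C[C@@H]2C[C@H]([C@H]1C)C2(C)C)[C@H](C)C=C | intermediate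
7 | (3R,4R,5S)-3,5-dimethyloct-1-en-7-yn-4-ol (syn,syn triad) | C#CC[C@H](C)[C@@H](O)[C@H](C)C=C | intermediate
8 | triethyl{[(3R,4R,5S)-3,5-dimethyloct-1-en-7-yn-4-yl]oxy}silane | C#CC[C@H](C)[C@@H](O[Si](CC)(CC)CC)[C@H](C)C=C | intermediate
9 | methyl levulinate (methyl 4-oxopentanoate) | CC(=O)CCC(=O)OC | starting material
10 | methyl 3-(2-methyl-1,3-dioxolan-2-yl)propanoate | COC(=O)CCC1(C)OCCO1 | intermediate
11 | lithium enolate of 10 | CO/C([O-])=C\CC1(C)OCCO1.[Li+] | intermediate
12 | methyl 2-acetyl-3-(2-methyl-1,3-dioxolan-2-yl)propanoate (racemic; the centre becomes sp2 in step 8) | COC(=O)C(CC1(C)OCCO1)C(C)=O | intermediate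
13 | chelated sodium enolate of 12 | COC(=O)/C(CC1(C)OCCO1)=C(/C)[O-].[Na+] | intermediate
14 | methyl (Z)-2-[(2-methyl-1,3-dioxolan-2-yl)methyl]-3-(triflyloxy)but-2-enoate | COC(=O)/C(CC1(C)OCCO1)=C(/C)OS(=O)(=O)C(F)(F)F | intermediate
15 | methyl (2Z,7S,8R,9R)-3,7,9-trimethyl-2-[(2-methyl-1,3-dioxolan-2-yl)methyl]-8-(triethylsilyloxy)undeca-2,10-dien-4-ynoate | COC(=O)/C(CC1(C)OCCO1)=C(/C)C#CC[C@H](C)[C@@H](O[Si](CC)(CC)CC)[C@H](C)C=C | intermediate
16 | (2Z,7S,8R,9R)-3,7,9-trimethyl-2-[(2-methyl-1,3-dioxolan-2-yl)methyl]-8-(triethylsilyloxy)undeca-2,10-dien-4-ynoic acid | OC(=O)/C(CC1(C)OCCO1)=C(/C)C#CC[C@H](C)[C@@H](O[Si](CC)(CC)CC)[C@H](C)C=C | intermediate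
17 | 6-[(2S,3R,4R)-2,4-dimethyl-3-(triethylsilyloxy)hex-5-en-1-yl]-4-methyl-3-[(2-methyl-1,3-dioxolan-2-yl)methyl]-2H-pyran-2-one | CC1(OCCO1)CC2=C(C)C=C(OC2=O)C[C@H](C)[C@@H](O[Si](CC)(CC)CC)[C@H](C)C=C | intermediate
18 | 2-methyl-2-vinyloxirane (isoprene monoepoxide, racemic) | CC1(C=C)CO1 | starting material
19 | (S)-2-methyl-2-(nitromethyl)but-3-en-1-ol | [O-][N+](=O)C[C@](C)(C=C)CO | intermediate
20 | (S)-tert-butyldimethyl{[2-methyl-2-(nitromethyl)but-3-en-1-yl]oxy}silane | [O-][N+](=O)C[C@](C)(C=C)CO[Si](C)(C)C(C)(C)C | intermediate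
21 | sodium nitronate of 20 | [Na+].[O-][N+]([O-])=C[C@](C)(C=C)CO[Si](C)(C)C(C)(C)C | intermediate
22 | (R)-2-[(tert-butyldimethylsilyloxy)methyl]-2-methylbut-3-enal | O=C[C@](C)(C=C)CO[Si](C)(C)C(C)(C)C | intermediate
23 | (S)-tert-butyl[(2-ethenyl-2-methylbut-3-yn-1-yl)oxy]dimethylsilane | C#C[C@](C)(C=C)CO[Si](C)(C)C(C)(C)C | intermediate
24 | (E)-alkenyl(dimethyl)alane from carboalumination of 23 | C[Al](C)/C=C(\C)[C@](C)(C=C)CO[Si](C)(C)C(C)(C)C | intermediate
25 | tert-butyl{[(2S,3E)-2-ethenyl-4-iodo-2,3-dimethylbut-3-en-1-yl]oxy}dimethylsilane | I/C=C(\C)[C@](C)(C=C)CO[Si](C)(C)C(C)(C)C | intermediate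
26 | methyl (2E,4S,5E)-4-[(tert-butyldimethylsilyloxy)methyl]-6-iodo-4,5-dimethylhexa-2,5-dienoate | I/C=C(\C)[C@](C)(/C=C/C(=O)OC)CO[Si](C)(C)C(C)(C)C | intermediate
27 | methyl (2E,4S,5E,7E,9R,10R,11S)-4-[(tert-butyldimethylsilyloxy)methyl]-4,5,9,11-tetramethyl-12-{4-methyl-3-[(2-methyl-1,3-dioxolan-2-yl)methyl]-2-oxo-2H-pyran-6-yl}-10-(triethylsilyloxy)dodeca-2,5,7-trienoate | CC1(OCCO1)CC2=C(C)C=C(OC2=O)C[C@H](C)[C@@H](O[Si](CC)(CC)CC)[C@H](C)/C=C/C=C(\C)[C@](C)(/C=C/C(=O)OC)CO[Si](C)(C)C(C)(C)C | intermediate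
28 | bridged 2-oxabicyclo[2.2.2]oct-5-en-3-one cycloadduct of 27, ring B fused at C4a–C8a (one of the two convergent bridge orientations is drawn) | CC1(OCCO1)C[C@]23C(=O)O[C@@]4(C=C2C)C[C@H](C)[C@@H](O[Si](CC)(CC)CC)[C@H](C)[C@H]4[C@@H]3/C=C(\C)[C@](C)(/C=C/C(=O)OC)CO[Si](C)(C)C(C)(C)C | intermediate
29 | (1R,2R,3S,8S,8aR)-1,2,3,4,8,8a-hexahydronaphthalene with C1, C3, C6 methyl groups, C2 OSiEt3, C7 (2-methyl-1,3-dioxolan-2-yl)methyl, and at C8 the (E,S,E) side chain as methyl ester and TBS ether | CC1(OCCO1)CC2=C(C)C=C3C[C@H](C)[C@@H](O[Si](CC)(CC)CC)[C@H](C)[C@H]3[C@@H]2/C=C(\C)[C@](C)(/C=C/C(=O)OC)CO[Si](C)(C)C(C)(C)C | intermediate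
30 | C2 alcohol (1R,2R,3S,8S,8aR) corresponding to 29 | CC1(OCCO1)CC2=C(C)C=C3C[C@H](C)[C@@H](O)[C@H](C)[C@H]3[C@@H]2/C=C(\C)[C@](C)(/C=C/C(=O)OC)CO[Si](C)(C)C(C)(C)C | intermediate
31 | C2 ketone (1R,3S,8S,8aR), methyl ester, TBS ether, dioxolane | CC1(OCCO1)CC2=C(C)C=C3C[C@H](C)C(=O)[C@H](C)[C@H]3[C@@H]2/C=C(\C)[C@](C)(/C=C/C(=O)OC)CO[Si](C)(C)C(C)(C)C | intermediate
32 | carboxylic acid corresponding to 31 (TBS ether and dioxolane retained) | CC1(OCCO1)CC2=C(C)C=C3C[C@H](C)C(=O)[C@H](C)[C@H]3[C@@H]2/C=C(\C)[C@](C)(/C=C/C(=O)O)CO[Si](C)(C)C(C)(C)C | intermediate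
33 | CNP0260948.1: (2E,4S,5E)-4-(hydroxymethyl)-4,5-dimethylhexa-2,5-dienoic acid carrying at C6 the (1R,3S,8S,8aR)-1,3,6-trimethyl-2-oxo-7-(2-oxopropyl)-1,2,3,4,8,8a-hexahydronaphthalen-8-yl group | CC(=O)CC1=C(C)C=C2C[C@H](C)C(=O)[C@H](C)[C@H]2[C@@H]1/C=C(\C)[C@](C)(/C=C/C(=O)O)CO | target

**Step count and risks**

Total: 23 steps. Longest linear sequence: 14 steps (steps 1–5, 9–11, 18–23).

Steps most likely to fail:

1. Step 19 (key step). The fully substituted pyrone may react too slowly with the unactivated alkene, which would force temperatures at which [1,5]-hydrogen shifts scramble the product diene. The fallback sets out from acid 16 and uses a halogen-activated pyrone. Bromolactonisation of 16 (NBS, NaHCO3, MeCN, 0 °C) in place of step 11 should give the 5-bromo-2-pyrone F1. Heck coupling with 26 under the conditions of step 18, where the vinyl iodide undergoes oxidative addition much faster than the pyrone bromide, gives the bromopyrone trienoate F2. The more reactive bromopyrone should cyclise at lower temperature to the bridged bromolactone F3, which loses CO2 on further warming to the bromodiene F4. Palladium-catalysed formate reduction (Pd(OAc)2, PPh3, HCO2H, Et3N, DMF, 60 °C) then removes the bromine and returns to the route at 29.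

2. Step 18. Double-bond migration after insertion, or capture of the alkenylpalladium by the enoate of 26, may erode the Heck coupling. The fallback sets out from 17. Cross-metathesis with vinylboronic acid pinacol ester (second-generation Hoveyda–Grubbs catalyst, CH2Cl2, 40 °C) should give the (E)-alkenylboronate F5. Suzuki coupling of F5 with 26 (Pd(PPh3)4, K3PO4, THF/H2O, rt) forms the same C–C bond under transmetalation control and returns to the route at 27.

3. Step 4. The Felkin-type addition required is the mismatched mode for a (Z)-crotyl reagent, so diastereoselectivity may be poor. The fallback sets out from aldehyde 5. A boron-mediated Evans syn-aldol reaction with (S)-4-benzyl-3-propionyloxazolidin-2-one (Bu2BOTf, Et3N, CH2Cl2, −78 °C), which is under strong auxiliary control, should give the aldol adduct F6. Silylation (Et3SiOTf, 2,6-lutidine) gives the silyl ether F7, reduction with LiBH4 gives the primary alcohol F8, and Dess–Martin oxidation gives the aldehyde F9. Wittig methylenation (Ph3P=CH2, THF, 0 °C) returns to the route at 8.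

Further compounds
F1 | step 19 | 5-bromo-6-[(2S,3R,4R)-2,4-dimethyl-3-(triethylsilyloxy)hex-5-en-1-yl]-4-methyl-3-[(2-methyl-1,3-dioxolan-2-yl)methyl]-2H-pyran-2-one | CC1(OCCO1)CC2=C(C)C(Br)=C(OC2=O)C[C@H](C)[C@@H](O[Si](CC)(CC)CC)[C@H](C)C=C
F2 | step 19 | 5-bromo analogue of pyrone trienoate 27 | CC1(OCCO1)CC2=C(C)C(Br)=C(OC2=O)C[C@H](C)[C@@H](O[Si](CC)(CC)CC)[C@H](C)/C=C/C=C(\C)[C@](C)(/C=C/C(=O)OC)CO[Si](C)(C)C(C)(C)C
F3 | step 19 | bridged bromolactone, bromo analogue of 28 | CC1(OCCO1)C[C@]23C(=O)O[C@@]4(C(Br)=C2C)C[C@H](C)[C@@H](O[Si](CC)(CC)CC)[C@H](C)[C@H]4[C@@H]3/C=C(\C)[C@](C)(/C=C/C(=O)OC)CO[Si](C)(C)C(C)(C)C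
F4 | step 19 | C5-bromo analogue of bicyclic diene 29 | CC1(OCCO1)CC2=C(C)C(Br)=C3C[C@H](C)[C@@H](O[Si](CC)(CC)CC)[C@H](C)[C@H]3[C@@H]2/C=C(\C)[C@](C)(/C=C/C(=O)OC)CO[Si](C)(C)C(C)(C)C
F5 | step 18 | (E)-alkenylboronic acid pinacol ester of pyrone 17 | CC1(OCCO1)CC2=C(C)C=C(OC2=O)C[C@H](C)[C@@H](O[Si](CC)(CC)CC)[C@H](C)/C=C/B3OC(C)(C)C(C)(C)O3
F6 | step 4 | (S)-4-benzyl-3-[(2S,3R,4S)-3-hydroxy-2,4-dimethylhept-6-ynoyl]oxazolidin-2-one | C#CC[C@H](C)[C@@H](O)[C@H](C)C(=O)N1[C@@H](Cc2ccccc2)COC1=O
F7 | step 4 | (S)-4-benzyl-3-[(2S,3R,4S)-2,4-dimethyl-3-(triethylsilyloxy)hept-6-ynoyl]oxazolidin-2-one | C#CC[C@H](C)[C@@H](O[Si](CC)(CC)CC)[C@H](C)C(=O)N1[C@@H](Cc2ccccc2)COC1=O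
F8 | step 4 | (2R,3R,4S)-2,4-dimethyl-3-(triethylsilyloxy)hept-6-yn-1-ol | C#CC[C@H](C)[C@@H](O[Si](CC)(CC)CC)[C@H](C)CO
F9 | step 4 | (2S,3R,4S)-2,4-dimethyl-3-(triethylsilyloxy)hept-6-ynal | C#CC[C@H](C)[C@@H](O[Si](CC)(CC)CC)[C@H](C)C=O
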